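## Retrosynthetic overview

1. Target 24 ⇒ 23 by late epoxidation of the E‑C4=C5 alkene; 23 ⇒ 19 by silyl→acetyl exchange at O‑13 and tigloylation at O‑8.
2. 19 ⇒ 16: the ten‑membered carbocycle is made by ring expansion of the α‑methylene‑γ‑butyrolactone (O8–C1 acyl bond); C‑2 attacks C‑1 and O‑8 is expelled from the ring (new C1–C2 bond).
3. 16 ⇒ 13 + 4: butenolide by Ni/Cr coupling of a β‑iodoacrylate with an enal, then lactonisation (C6–C7 bond, sets C‑6).
4. 13 ⇒ 10 by iodo‑aldol with CH2O (C11–C13); 10 ⇒ 6 + 7 by asymmetric carboxyallylation–lactonisation (C8–C9, sets C‑8); 4 ⇐ 1 by carboalumination.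
5. Ring order: γ‑lactone (C1/O8) → butenolide → ten‑membered carbocycle (ring expansion) → epoxide.

Assumption: germacrane numbering (C‑1 to C‑15) is used throughout, compounds 1, 5, 7 and 20 are taken as commercial, and C‑6 is R in the 4,5‑alkene intermediates but S in the target only because the CIP ranking of C‑5 and C‑7 changes on epoxidation.

## Route

Step 1
Reactants: 1 but‑3‑yn‑1‑ol
Product: 3 (2E)-3-methylpent-2-ene-1,5-diol, via alkenylalane 2 (not isolated)
Conditions: AlMe3 (3 equiv), Cp2ZrCl2 (25 mol%), CH2Cl2, 0 °C→rt; then n‑BuLi, THF, −78 °C; (CH2O)n, −78 °C→rt; aq. HCl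
Reagents that add atoms: trimethylaluminium (C[Al](C)C); formaldehyde as paraformaldehyde (C=O)
Why: Negishi Zr‑catalysed carboalumination adds Me–Al syn across the terminal alkyne (Me to the internal carbon), and the derived alkenylalanate is hydroxymethylated with retention, which fixes the E‑trisubstituted C4=C5 alkene.

Step 2
Reactants: 3 (2E)-3-methylpent-2-ene-1,5-diol
Product: 4 (2E)-5-hydroxy-3-methylpent-2-enal
Conditions: activated MnO2, CH2Cl2, rt
Reagents that add atoms: none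
Why: Chemoselective MnO2 allylic oxidation converts only the allylic primary alcohol into the enal and leaves the saturated alcohol and the E geometry untouched.

Step 3
Reactants: 5 methyl 4‑hydroxybut‑2‑ynoate
Product: 6 methyl 4‑oxobut‑2‑ynoate
Conditions: Dess–Martin periodinane, CH2Cl2, 0 °C→rt; filtered solution used at once
Reagents that add atoms: none
Why: Dess–Martin oxidation of the propargylic alcohol under neutral conditions gives the sensitive ynal without touching the ynoate.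

Step 4
Reactants: 6 methyl 4‑oxobut‑2‑ynoate; 7 methyl 2‑(bromomethyl)prop‑2‑enoate
Product: 10 methyl 3-[(2S)-4-methylidene-5-oxooxolan-2-yl]prop-2-ynoate, via silyl ether 8 (not isolated), via hydroxy diester 9 (not isolated)
Conditions: CrCl2 (10 mol%), chiral carbazole‑bis(oxazoline) ligand (11 mol%, enantiomer giving 8S), Mn (2 equiv), TMSCl (1.5 equiv), i‑Pr2NEt (30 mol%), THF, rt; then 1 M HCl, THF, rt
Reagents that add atoms: none
Why: Catalytic asymmetric Nozaki–Hiyama (Barbier‑type) 2‑(alkoxycarbonyl)allylation, in which the chiral Cr(III)–allyl adds 1,2 to the aldehyde only and the ligand sets C‑8 as S, after which acid removes the silyl group and closes the α‑methylene‑γ‑butyrolactone.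

Step 5
Reactants: 10 methyl 3-[(2S)-4-methylidene-5-oxooxolan-2-yl]prop-2-ynoate
Product: 12 methyl (2Z)-2-(hydroxymethyl)-3-iodo-3-[(2S)-4-methylidene-5-oxooxolan-2-yl]prop-2-enoate, via magnesium iodoallenolate 11 (not isolated)
Conditions: MgI2 (1.5 equiv), monomeric CH2O (THF solution, 3 equiv), CH2Cl2, −20→0 °C; aq. NH4Cl
Reagents that add atoms: magnesium iodide ([Mg+2].[I-].[I-]); formaldehyde (C=O)
Why: Halo‑aldol (iodo‑Baylis–Hillman‑type) reaction, in which iodide adds to the ynoate β‑carbon and the Mg‑chelated allenolate is hydroxymethylated at C‑11 to give the Z isomer with iodine cis to the ester, as the later lactonisation requires.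

Step 6
Reactants: 12 methyl (2Z)-2-(hydroxymethyl)-3-iodo-3-[(2S)-4-methylidene-5-oxooxolan-2-yl]prop-2-enoate
Product: 13 methyl (2Z)-2-({[tert-butyl(dimethyl)silyl]oxy}methyl)-3-iodo-3-[(2S)-4-methylidene-5-oxooxolan-2-yl]prop-2-enoate
Conditions: TBSCl, imidazole, DMF, 0 °C→rt
Reagents that add atoms: tert‑butyldimethylsilyl chloride (CC(C)(C)[Si](C)(C)Cl)
Why: Standard silylation of the only hydroxyl masks O‑13 as a non‑reducible, non‑acidic ether for the organometallic steps.

Step 7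
Reactants: 13 methyl (2Z)-2-({[tert-butyl(dimethyl)silyl]oxy}methyl)-3-iodo-3-[(2S)-4-methylidene-5-oxooxolan-2-yl]prop-2-enoate; 4 (2E)-5-hydroxy-3-methylpent-2-enal
Product: 15 (5R)-3-({[tert-butyl(dimethyl)silyl]oxy}methyl)-5-[(1E)-4-hydroxy-2-methylbut-1-en-1-yl]-4-[(2S)-4-methylidene-5-oxooxolan-2-yl]furan-2(5H)-one, via open-chain hydroxy ester 14 (not isolated)
Conditions: CrCl2 (4 equiv), NiCl2 (2 mol%), Kishi‑type chiral oxazoline–sulfonamide ligand (4.4 equiv, recovered; enantiomer giving 6R), Et3N (4.4 equiv), THF, rt; aq. NH4Cl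
Reagents that add atoms: none
Why: Nozaki–Hiyama–Kishi coupling, in which Ni inserts into the activated vinyl C–I bond and the alkenylchromium adds 1,2 to the enal with retention of alkene geometry under ligand control to set C‑6 (R), after which the cis ester lactonises to the butenolide.

Step 8
Reactants: 15 (5R)-3-({[tert-butyl(dimethyl)silyl]oxy}methyl)-5-[(1E)-4-hydroxy-2-methylbut-1-en-1-yl]-4-[(2S)-4-methylidene-5-oxooxolan-2-yl]furan-2(5H)-one
Product: 16 (5R)-3-({[tert-butyl(dimethyl)silyl]oxy}methyl)-5-[(1E)-4-iodo-2-methylbut-1-en-1-yl]-4-[(2S)-4-methylidene-5-oxooxolan-2-yl]furan-2(5H)-one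
Conditions: I2, PPh3, imidazole, CH2Cl2, 0 °C
Reagents that add atoms: iodine (II)
Why: Appel iodination converts the primary alcohol into the iodide by SN2 under neutral conditions that leave both lactones and the silyl ether intact.

Step 9
Reactants: 16 (5R)-3-({[tert-butyl(dimethyl)silyl]oxy}methyl)-5-[(1E)-4-iodo-2-methylbut-1-en-1-yl]-4-[(2S)-4-methylidene-5-oxooxolan-2-yl]furan-2(5H)-one
Product: 19 (4E,6R,8S)-13-(tert-butyldimethylsilyloxy)-8-hydroxy-1-oxogermacra-4,7(11),10(14)-trien-12,6-olide, via alkylsamarium 17 (not isolated), via bridged samarium hemiketalate 18 (not isolated)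
Conditions: SmI2 (2.5 equiv, 0.1 M in THF), NiI2 (2 mol%), THF, −78→−20 °C, syringe‑pump addition of 16 to 2 mM; aq. NH4Cl
Reagents that add atoms: none
Why: Proposed new method: SmI2/cat. NiI2 in HMPA‑free THF is expected to reduce only the primary C–I bond to the alkylsamarium 17, whose sole reachable electrophile is the lactone carbonyl C‑1 (attack on the butenolide C=O or its β‑carbon would put the E‑C4=C5 unit in a 6‑ to 8‑membered ring), so 1,2‑addition gives the bridged hemiketalate 18, which masks the nascent enone from further reduction and on protonation expels O‑8, i.e. the five‑membered lactone is expanded to the ten‑membered γ‑hydroxy‑α‑methylene ketone by O→C acyl transfer; the closest known reaction is the SmI2‑promoted intramolecular nucleophilic acyl substitution of ω‑iodoalkyl lactones (ring expansion to seven‑ to nine‑membered hydroxy cycloalkanones), not yet shown for an α‑alkylidene lactone, a ten‑membered ring or an unsaturated polyfunctional tether.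

Step 10
Reactants: 19 (4E,6R,8S)-13-(tert-butyldimethylsilyloxy)-8-hydroxy-1-oxogermacra-4,7(11),10(14)-trien-12,6-olide; 20 (2E)-2-methylbut-2-enoyl chloride (tigloyl chloride)
Product: 21 (4E,6R,8S)-13-(tert-butyldimethylsilyloxy)-1-oxo-8-[(2E)-2-methylbut-2-enoyloxy]germacra-4,7(11),10(14)-trien-12,6-olide
Conditions: pyridine, DMAP (cat.), CH2Cl2, 0 °C→rt
Reagents that add atoms: none
Why: DMAP‑catalysed acylation of the only free hydroxyl drains the hydroxy ketone/hemiketal equilibrium towards the open 8‑O‑ester, and the E‑configured tigloyl group does not isomerise.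

Step 11
Reactants: 21 (4E,6R,8S)-13-(tert-butyldimethylsilyloxy)-1-oxo-8-[(2E)-2-methylbut-2-enoyloxy]germacra-4,7(11),10(14)-trien-12,6-olide
Product: 23 (4E,6R,8S)-13-acetoxy-1-oxo-8-[(2E)-2-methylbut-2-enoyloxy]germacra-4,7(11),10(14)-trien-12,6-olide, via primary alcohol 22 (not isolated)
Conditions: HF·pyridine, pyridine/THF, 0 °C→rt; then Ac2O, DMAP, same pot, 0 °C→rt
Reagents that add atoms: acetic anhydride (CC(=O)OC(C)=O)
Why: Fluoride desilylation followed by in‑situ acetylation of the liberated primary allylic alcohol installs the 13‑acetate under weakly acidic to neutral conditions that spare the base‑sensitive butenolide γ‑H.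

Step 12
Reactants: 23 (4E,6R,8S)-13-acetoxy-1-oxo-8-[(2E)-2-methylbut-2-enoyloxy]germacra-4,7(11),10(14)-trien-12,6-olide
Product: 24 (4R,5R,6S,8S)-13-acetoxy-4,5-epoxy-1-oxo-8-[(2E)-2-methylbut-2-enoyloxy]germacra-7(11),10(14)-dien-12,6-olide (CNP0225286.1)
Conditions: dimethyldioxirane (1.1 equiv), acetone/CH2Cl2, 0 °C
Reagents that add atoms: dimethyldioxirane (CC1(C)OO1)
Why: Electrophilic DMDO epoxidation attacks only the electron‑rich trisubstituted E‑C4=C5 alkene (enone, butenolide and tiglate alkenes are electron‑poor) and, by analogy with the facial bias of related 6,12‑germacranolides, is expected to approach from the exposed outer face of the ring‑perpendicular alkene, giving the trans (4R,5R)‑epoxide.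

## Compound list

1 | but‑3‑yn‑1‑ol | C#CCCO | starting material
2 | alkenylalane: dimethyl{(1E)-4-[(dimethylalumanyl)oxy]-2-methylbut-1-en-1-yl}alumane | C[Al](C)/C=C(\C)CCO[Al](C)C | intermediate (not isolated)
3 | (2E)-3-methylpent-2-ene-1,5-diol | OC/C=C(\C)CCO | intermediate
4 | (2E)-5-hydroxy-3-methylpent-2-enal | O=C/C=C(\C)CCO | intermediate
5 | methyl 4‑hydroxybut‑2‑ynoate | COC(=O)C#CCO | starting material
6 | methyl 4‑oxobut‑2‑ynoate | COC(=O)C#CC=O | intermediate
7 | methyl 2‑(bromomethyl)prop‑2‑enoate | COC(=O)C(=C)CBr | starting material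
8 | dimethyl (4S)-2-methylidene-4-[(trimethylsilyl)oxy]hept-5-ynedioate | COC(=O)C#C[C@H](CC(=C)C(=O)OC)O[Si](C)(C)C | intermediate (not isolated)
9 | dimethyl (4S)-4-hydroxy-2-methylidenehept-5-ynedioate | COC(=O)C#C[C@H](CC(=C)C(=O)OC)O | intermediate (not isolated)
10 | methyl 3-[(2S)-4-methylidene-5-oxooxolan-2-yl]prop-2-ynoate | COC(=O)C#C[C@@H]1CC(=C)C(=O)O1 | intermediate
11 | magnesium iodoallenolate of 10 (iodomagnesium ketene acetal, C‑8 S) | COC(O[Mg]I)=C=C(I)[C@@H]1CC(=C)C(=O)O1 | intermediate (not isolated)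
12 | methyl (2Z)-2-(hydroxymethyl)-3-iodo-3-[(2S)-4-methylidene-5-oxooxolan-2-yl]prop-2-enoate | COC(=O)/C(CO)=C(\I)[C@@H]1CC(=C)C(=O)O1 | intermediate
13 | methyl (2Z)-2-({[tert-butyl(dimethyl)silyl]oxy}methyl)-3-iodo-3-[(2S)-4-methylidene-5-oxooxolan-2-yl]prop-2-enoate | COC(=O)/C(CO[Si](C)(C)C(C)(C)C)=C(\I)[C@@H]1CC(=C)C(=O)O1 | intermediate
14 | open‑chain hydroxy ester: methyl (4R,5E)-2-(TBSOCH2)-4,8-dihydroxy-6-methyl-3-[(2S)-4-methylidene-5-oxooxolan-2-yl]octa-2,5-dienoate, CO2Me cis to C‑4 (formed as its Cr alkoxide) | COC(=O)/C(CO[Si](C)(C)C(C)(C)C)=C(\[C@H](O)/C=C(\C)CCO)[C@@H]1CC(=C)C(=O)O1 | intermediate (not isolated)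
15 | (5R)-3-({[tert-butyl(dimethyl)silyl]oxy}methyl)-5-[(1E)-4-hydroxy-2-methylbut-1-en-1-yl]-4-[(2S)-4-methylidene-5-oxooxolan-2-yl]furan-2(5H)-one | C=C1C[C@H](OC1=O)C2=C(CO[Si](C)(C)C(C)(C)C)C(=O)O[C@@H]2/C=C(\C)CCO | intermediate
16 | (5R)-3-({[tert-butyl(dimethyl)silyl]oxy}methyl)-5-[(1E)-4-iodo-2-methylbut-1-en-1-yl]-4-[(2S)-4-methylidene-5-oxooxolan-2-yl]furan-2(5H)-one | C=C1C[C@H](OC1=O)C2=C(CO[Si](C)(C)C(C)(C)C)C(=O)O[C@@H]2/C=C(\C)CCI | intermediate
17 | alkylsamarium(III) diiodide derived from 16 (Sm at C‑2) | C=C1C[C@H](OC1=O)C2=C(CO[Si](C)(C)C(C)(C)C)C(=O)O[C@@H]2/C=C(\C)CC[Sm](I)I | intermediate (not isolated)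
18 | bridged samarium hemiketalate: (1R,4E,6R,8S)-13-(TBSO)-1-(diiodosamariooxy)-1,8-epoxygermacra-4,7(11),10(14)-trien-12,6-olide | C=C1C[C@@H]2O[C@@]1(O[Sm](I)I)CC/C(C)=C/[C@H]1OC(=O)C(CO[Si](C)(C)C(C)(C)C)=C12 | intermediate (not isolated)
19 | (4E,6R,8S)-13-(tert-butyldimethylsilyloxy)-8-hydroxy-1-oxogermacra-4,7(11),10(14)-trien-12,6-olide | C=C1C[C@H](O)C2=C(CO[Si](C)(C)C(C)(C)C)C(=O)O[C@@H]2/C=C(\C)CCC1=O | intermediate
20 | (2E)-2-methylbut-2-enoyl chloride (tigloyl chloride) | C/C=C(\C)C(=O)Cl | starting material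
21 | (4E,6R,8S)-13-(tert-butyldimethylsilyloxy)-1-oxo-8-[(2E)-2-methylbut-2-enoyloxy]germacra-4,7(11),10(14)-trien-12,6-olide | C=C1C[C@H](OC(=O)/C(C)=C/C)C2=C(CO[Si](C)(C)C(C)(C)C)C(=O)O[C@@H]2/C=C(\C)CCC1=O | intermediate
22 | (4E,6R,8S)-13-hydroxy-1-oxo-8-[(2E)-2-methylbut-2-enoyloxy]germacra-4,7(11),10(14)-trien-12,6-olide | C=C1C[C@H](OC(=O)/C(C)=C/C)C2=C(CO)C(=O)O[C@@H]2/C=C(\C)CCC1=O | intermediate (not isolated)
23 | (4E,6R,8S)-13-acetoxy-1-oxo-8-[(2E)-2-methylbut-2-enoyloxy]germacra-4,7(11),10(14)-trien-12,6-olide | C=C1C[C@H](OC(=O)/C(C)=C/C)C2=C(COC(C)=O)C(=O)O[C@@H]2/C=C(\C)CCC1=O | intermediate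
24 | (4R,5R,6S,8S)-13-acetoxy-4,5-epoxy-1-oxo-8-[(2E)-2-methylbut-2-enoyloxy]germacra-7(11),10(14)-dien-12,6-olide | C=C1C[C@H](OC(=O)/C(C)=C/C)C2=C(COC(C)=O)C(=O)O[C@@H]2[C@H]2O[C@]2(C)CCC1=O | target

## Step count and risks

Total steps: 12. Longest linear sequence: 10 (steps 3–12: 5 → 6 → 10 → 12 → 13 → 15 → 16 → 19 → 21 → 23 → 24).

Three steps most likely to fail:

1. Step 9 (the proposed new ring expansion). SmI2 may reduce the butenolide or the α‑methylene lactone, and the ten‑membered closure may lose to simple C‑2 reduction or to 1,4‑addition at C‑14. The fallback uses known chemistry and closes the carbocycle at C1–C10 by an intramolecular Nozaki–Hiyama–Kishi reaction; it sets out from 6 and comes back at 21. Cr‑catalysed asymmetric 2‑bromoallylation of 6 with 2,3‑dibromopropene (conditions of step 4) gives methyl (4S)-6-bromo-4-hydroxyhept-6-en-2-ynoate F1. The iodo‑aldol of step 5 gives the Z‑iodo diol F2. TBSCl/imidazole at −20 °C silylates the primary alcohol to give F3, and 20/pyridine/DMAP acylates the secondary alcohol to give the tiglate F4. Pent‑4‑yn‑1‑ol is taken through the chemistry of steps 1 and 2 to (2E)-3-methylhex-2-ene-1,6-diol F5 and then (2E)-6-hydroxy-3-methylhex-2-enal F6. Ni/Cr coupling of the vinyl iodide of F4 with F6 as in step 7 (the vinyl bromide is untouched) gives the butenolide alcohol F7. Dess–Martin oxidation gives the aldehyde F8. CrCl2/NiCl2 in DMSO at high dilution closes the ten‑membered ring to the allylic alcohol F9 (both C‑1 epimers), and Dess–Martin oxidation gives 21.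

2. Step 5 (iodo‑aldol). Iodide and formaldehyde may also engage the α‑methylene lactone, and the hindered ynoate may give E/Z mixtures. The fallback runs the iodo‑aldol before any second Michael acceptor exists; it sets out from 5 and comes back at 13. PMB trichloroacetimidate with catalytic TfOH gives the PMB ether F10. MgI2/CH2O gives the Z‑iodo alcohol F11, and TBSCl/imidazole gives the silyl ether F12. DDQ gives the allylic alcohol F13, and MnO2 gives the β‑iodo enal F14. Cr‑catalysed asymmetric carboxyallylation with 7 followed by acid lactonisation (conditions of step 4) gives 13.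

3. Step 12 (epoxidation). The facial selectivity rests on analogy and may favour the (4S,5S)‑epoxide. The fallback is a two‑step halohydrin route that delivers oxygen to the face opposite to the one a direct oxidant attacks; it sets out from 23 and comes back at 24. NBS in aqueous THF gives the (4R,5S)‑bromohydrin F15 (bromonium on the exposed face, water at tertiary C‑4 from the other face), and Ag2O in CH2Cl2 closes the epoxide with inversion at C‑5 to give 24.

## Further compounds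

F1 | step 9 | methyl (4S)-6-bromo-4-hydroxyhept-6-en-2-ynoate | COC(=O)C#C[C@H](CC(Br)=C)O
F2 | step 9 | methyl (2Z,4S)-6-bromo-4-hydroxy-2-(hydroxymethyl)-3-iodohepta-2,6-dienoate | COC(=O)/C(CO)=C(\I)[C@H](CC(Br)=C)O
F3 | step 9 | methyl (2Z,4S)-6-bromo-2-({[tert-butyl(dimethyl)silyl]oxy}methyl)-4-hydroxy-3-iodohepta-2,6-dienoate | COC(=O)/C(CO[Si](C)(C)C(C)(C)C)=C(\I)[C@H](CC(Br)=C)O
F4 | step 9 | methyl (2Z,4S)-6-bromo-2-({[tert-butyl(dimethyl)silyl]oxy}methyl)-3-iodo-4-[(2E)-2-methylbut-2-enoyloxy]hepta-2,6-dienoate | COC(=O)/C(CO[Si](C)(C)C(C)(C)C)=C(\I)[C@H](CC(Br)=C)OC(=O)/C(C)=C/C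
F5 | step 9 | (2E)-3-methylhex-2-ene-1,6-diol | OC/C=C(\C)CCCO
F6 | step 9 | (2E)-6-hydroxy-3-methylhex-2-enal | O=C/C=C(\C)CCCO
F7 | step 9 | (1S)-3-bromo-1-[(2R)-4-({[tert-butyl(dimethyl)silyl]oxy}methyl)-2-[(1E)-5-hydroxy-2-methylpent-1-en-1-yl]-5-oxo-2,5-dihydrofuran-3-yl]but-3-en-1-yl (2E)-2-methylbut-2-enoate | C=C(Br)C[C@H](OC(=O)/C(C)=C/C)C1=C(CO[Si](C)(C)C(C)(C)C)C(=O)O[C@@H]1/C=C(\C)CCCO
F8 | step 9 | (1S)-3-bromo-1-[(2R)-4-({[tert-butyl(dimethyl)silyl]oxy}methyl)-2-[(1E)-2-methyl-5-oxopent-1-en-1-yl]-5-oxo-2,5-dihydrofuran-3-yl]but-3-en-1-yl (2E)-2-methylbut-2-enoate | C=C(Br)C[C@H](OC(=O)/C(C)=C/C)C1=C(CO[Si](C)(C)C(C)(C)C)C(=O)O[C@@H]1/C=C(\C)CCC=O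
F9 | step 9 | (4E,6R,8S)-13-(tert-butyldimethylsilyloxy)-1-hydroxy-8-[(2E)-2-methylbut-2-enoyloxy]germacra-4,7(11),10(14)-trien-12,6-olide (C‑1 epimers) | C=C1C[C@H](OC(=O)/C(C)=C/C)C2=C(CO[Si](C)(C)C(C)(C)C)C(=O)O[C@@H]2/C=C(\C)CCC1O
F10 | step 5 | methyl 4-[(4-methoxybenzyl)oxy]but-2-ynoate | COC(=O)C#CCOCc1ccc(OC)cc1
F11 | step 5 | methyl (2Z)-2-(hydroxymethyl)-3-iodo-4-[(4-methoxybenzyl)oxy]but-2-enoate | COC(=O)/C(CO)=C(\I)COCc1ccc(OC)cc1
F12 | step 5 | methyl (2Z)-2-({[tert-butyl(dimethyl)silyl]oxy}methyl)-3-iodo-4-[(4-methoxybenzyl)oxy]but-2-enoate | COC(=O)/C(CO[Si](C)(C)C(C)(C)C)=C(\I)COCc1ccc(OC)cc1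
F13 | step 5 | methyl (2Z)-2-({[tert-butyl(dimethyl)silyl]oxy}methyl)-4-hydroxy-3-iodobut-2-enoate | COC(=O)/C(CO[Si](C)(C)C(C)(C)C)=C(\I)CO
F14 | step 5 | methyl (2Z)-2-({[tert-butyl(dimethyl)silyl]oxy}methyl)-3-iodo-4-oxobut-2-enoate | COC(=O)/C(CO[Si](C)(C)C(C)(C)C)=C(\I)C=O
F15 | step 12 | (4R,5S,6S,8S)-13-acetoxy-5-bromo-4-hydroxy-1-oxo-8-[(2E)-2-methylbut-2-enoyloxy]germacra-7(11),10(14)-dien-12,6-olide | C=C1C[C@H](OC(=O)/C(C)=C/C)C2=C(COC(C)=O)C(=O)O[C@@H]2[C@H](Br)[C@](C)(O)CCC1=O
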